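## Structural features

The target is a flavonol: a 4H-chromen-4-one in which benzo ring A and pyranone ring C share the C4a–C8a bond, with phenyl ring B joined through the single C2–C1' bond. Ring C carries the enolic 3-OH beside the C4 carbonyl, ring A a free catechol at C6/C7 with no oxygen at C5, and ring B a free 4'-OH next to a 3'-O-prenyl ether. There is no stereocentre and no stereogenic double bond, so nothing has to be set or protected stereochemically. The problem is purely regiochemical: five oxygens, four free and one alkylated at a defined position of a catechol. The fragile groups are the aryl prenyl ether and the free catechol and flavonol enol. The prenyl ether is open to ionisation by acid, π-allyl cleavage by zerovalent palladium, oxidative cleavage by quinone oxidants and Claisen rearrangement on strong heating. The catechol and the enol oxidise in air under base. The real difficulty is the 6,7-dioxygenation of ring A without a 5-oxygen, together with keeping the two ring B oxygens differentiated to the end. The key step exploits the fact that ring C (O1, C2, C3–OH, C4=O, C4a, C8a) is the 3-hydroxy-4-pyranone ring of kojic acid 1. Its hydroxymethyl carbon is C8 and its free ring CH is C4a, so only C5, C6 and C7 are missing; hung on C8 as a 2,3-dioxygenated diene, they let ring A close by forming C4a–C5.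

## Logic of the disconnections

**23 ⇒ 22.** Only heteroatom–protecting-group bonds are cut: the three O–CH2 acetal bonds at O3, O7 and O4' and the O–Si bond at O6. The oxidation-prone catechol and enol are best freed last, and 22 is a stable, fully masked compound. The forward step must remove four groups in one operation without ionising the allylic C–O bond of the prenyl ether. That calls for dilute protic acid at ambient temperature and no basic or fluoride finish.

**22 ⇒ 21 ⇒ 20 (⇐ 19).** The C4a–C5 bond is cut and hydrogens are put back at C4a and C5. This leaves ring C as an intact, fully substituted pyranone and opens ring A to a butadienyl chain on C8a. The oxygen pattern of ring A is then written into an acyclic chain instead of being won by aromatic substitution. The forward step needs the pyranone and C6 cis across C7=C8, which is exactly what the 1E descriptor of 20 expresses, and an s-cis diene. It also needs a temperature below the Claisen rearrangement of the prenyl ether and an oxidant that spares the prenyl group. Because the preceding olefination should favour the other geometry, 20 is generated in the flask from its isomer 19 by light and drained by the ring closure. The dihydro compound 21 is oxidised at once by a heterogeneous manganese oxidant rather than a quinone.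

**19 ⇒ 18.** The O–Si bond at O6 is cut, which reveals C6 as the carbonyl of a methyl ketone. Only the methyl group (C5) has α-hydrogens, so enol silylation can give one diene only. The demand is a silylating agent that does not open the three acetals.

**18 ⇒ 13 + 17.** The C7=C8 double bond is cut by a phosphonate olefination. This splits off all three new ring A carbons with both oxygens already in place and makes the route convergent. The forward step asks a hindered α-alkoxy phosphonate anion to add to an electrophilic heteroaryl aldehyde. Geometry is not controlled and need not be.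

**13 ⇒ 12.** Only the oxidation level of C8 changes. The alcohol is the form in which this carbon comes with ring C. The oxidant must leave the prenyl alkene and the acetals alone.

**12 ⇒ 3 + 11.** The C2–C1' bond, the only link between rings C and B, is cut by a palladium-catalysed boronate coupling. Both partners are simple. The coupling must outrun hydrolytic substitution of the vinylogous acyl iodide and ionisation of the prenyl ether.

**3 ⇒ 2 ⇒ 1.** The O–CH2 acetal bond at the enol oxygen and then the C–I bond are cut. Iodination is directed by the free enol and so must come before protection. The mono-protection relies on the enol being far more acidic than the primary alcohol, which must stay free for the later oxidation.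

**11 ⇒ 9 ⇒ 7 + 8; 7 ⇒ 5 ⇒ 4.** In turn the C–B bond, the O–prenyl bond, the aryl C–O bond (made from the formyl C–C bond by oxygen insertion) and the O–CH2 acetal bond are cut. In 4 the two future ring B oxygens are already different, one a hydroxyl and one a formyl carbon, and the bromine marks C1'. The forward steps need aryl rather than hydride migration in the oxygen insertion. They also need halogen–metal exchange that is faster than deprotonation next to the allylic ether oxygen.

**17 ⇒ 15 ⇒ 14.** The C6–C7 bond is cut by acylation of an α-metalated phosphonate, and then the O–CH2 acetal bond. The C7 oxygen comes with the phosphonate. The acylation must stop after one addition, which an acetyl donor that rests at the tetrahedral stage secures.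

## Other disconnections considered

**Alternative 1:** The cut runs through ring B at C2'–C3' and C4'–C5'.
- **Forward step:** methyl coumalate A1 and the bis(trimethylsilyl) ketene acetal A2 of an O-prenyl glycolate would undergo [4+2] cycloaddition. The adduct then loses its carboxyl bridge and one silyloxy group to give methyl 4-hydroxy-3-(prenyloxy)benzoate A3.
- **In favour:** no metal is needed, and the regiochemistry follows from the polarisation of A1, whose C6 takes the nucleophilic carbon of A2. The catechol is also differentiated from the start, with the prenyl ether placed and the 4'-OH free in one step. On this point it is better than the chosen plan, which spends steps 3 to 5 to reach the same differentiation in 9.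
- **Against:** A2 is an allyl vinyl ether. It is set up for a [3,3] shift of the prenyl group onto carbon at or below the temperature a pyranone cycloaddition usually needs, and it is very moisture-sensitive. More seriously, the step builds the ring that poses no problem. Rings A and C, the 6,7-dioxygenation and the 3-OH would all remain to be made, presumably by a chalcone and oxidative cyclisation sequence from A3.
- **Comparison:** on mechanism the pyranone cycloaddition with extrusion is an established class and stands on firmer ground than step 13. On structure it solves the smaller part of the problem. On step economy it saves two or three steps on ring B but adds the whole classical construction of rings A and C, so no net gain is expected.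

**Alternative 2:** The cut removes C4 as a one-carbon unit, at C4a–C4 and C4–C3.
- **Forward step:** the ring A iodide A4, carbon monoxide A6 and the ring B α-(methoxymethoxy) ketone A5 would be joined by a zerovalent palladium catalyst with a wide-bite-angle bisphosphine and base. This carbonylative α-arylation of a ketone enolate gives the 2-alkoxy-1,3-diketone A7, with no ring closed yet.
- **In favour:** it is the most convergent of the four plans, with three components and two C–C bonds in one step. A7 holds every carbon and oxygen of the target at the right oxidation level. Ring A is bought as a trioxygenated benzene rather than built. The reaction class, like the closure of 2-hydroxyaryl 1,3-diketones to chromones, is known. On convergence, probable step count and precedent it is better than the chosen plan.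
- **Against:**
  - The enolate of A5 is more hindered than that of a simple aryl methyl ketone.
  - A4 is an electron-rich, ortho-substituted iodide that should add to palladium slowly.
  - The prenyl ether must endure zerovalent palladium, base and heat for longer than in step 7.
  - A7 is an enolisable diketone open to retro-Claisen cleavage.
  - Ring closure needs either selective removal of one acetal out of five or an acid treatment strong enough for cyclodehydration, which is harder on the prenyl ether than step 14.
- **Comparison:** the chosen plan avoids the acid-driven cyclodehydration and the long palladium exposure. It pays for this with more steps and an unprecedented key step.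

**Alternative 3:** The cut is at C3–C4 of ring C.
- **Forward step:** in the dialdehyde A8 a triazolium-derived carbene would turn the ring A aldehyde into an acyl anion equivalent. This adds to the tethered aliphatic aldehyde and closes ring C as the racemic trans dihydroflavonol A9.
- **In favour:** the conditions are organocatalytic and mild, with no palladium and no acid near the prenyl ether. Rings A and B come from simple aromatic pieces. The intramolecular acyloin closure to six-membered rings is established for aldehyde–ketone tethers. In mildness it is the equal or the better of the chosen plan.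
- **Against:**
  - A9 is at the wrong oxidation level. C2–C3 must be dehydrogenated in an extra step that destroys the two stereocentres the key step creates.
  - A8 is an α-aryl-α-aryloxy acetaldehyde, easily enolised and air-oxidised. Making it means unveiling two different aldehydes in one molecule.
  - The aliphatic aldehyde can also become the acyl donor. That would give the regioisomeric acyloin with the carbonyl at C3 and the hydroxyl at C4, and acyloins can equilibrate through the enediol.
- **Comparison:** on mechanism it has somewhat better precedent than step 13 but a selectivity question of its own. On structure the chosen plan has ring C at its final oxidation level from the start. On step economy the two are comparable, with one more redox step for the alternative.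

Key step: step 13

Remark on the chemistry: step 11 is assumed to give mainly the 3Z enone, as α-alkoxy phosphonates usually do; the plan does not depend on this because step 13 converts both geometric isomers.

Abbreviations: MOM = methoxymethyl; TBS = tert-butyldimethylsilyl; prenyl = 3-methylbut-2-en-1-yl; Ar = 4-(methoxymethoxy)-3-[(3-methylbut-2-en-1-yl)oxy]phenyl.

## Route

Step 1
Reactants: 1 kojic acid
Product: 2 5-hydroxy-2-(hydroxymethyl)-6-iodo-4H-pyran-4-one
Conditions: N-iodosuccinimide (1.05 equiv), DMF, 0 → 25 °C, dark
Reagents that add atoms: N-iodosuccinimide, O=C1CCC(=O)N1I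
Why: Electrophilic iodination of the enol at C6, the α-carbon of the enol and the only position activated by both the enol OH and the ring oxygen. Halogenation of 3-hydroxy-4-pyranones at this carbon is ordinary enol chemistry.

Step 2
Reactants: 2 5-hydroxy-2-(hydroxymethyl)-6-iodo-4H-pyran-4-one
Product: 3 2-(hydroxymethyl)-6-iodo-5-(methoxymethoxy)-4H-pyran-4-one
Conditions: MOMCl (1.05 equiv), K2CO3, acetone, 0 → 25 °C
Reagents that add atoms: chloromethyl methyl ether, COCCl
Why: Williamson-type O-alkylation of the potassium enolate. Carbonate deprotonates only the acidic enol OH, so with one equivalent of MOMCl the primary alcohol needed in step 8 stays free.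

Step 3
Reactants: 4 5-bromosalicylaldehyde
Product: 5 5-bromo-2-(methoxymethoxy)benzaldehyde
Conditions: MOMCl, iPr2NEt, CH2Cl2, 0 → 25 °C
Reagents that add atoms: chloromethyl methyl ether, COCCl
Why: Standard acetal protection of a phenol; it fixes the future 4'-oxygen before the second oxygen is created.

Step 4
Reactants: 5 5-bromo-2-(methoxymethoxy)benzaldehyde
Product: 7 5-bromo-2-(methoxymethoxy)phenol, via aryl formate 6 (not isolated)
Conditions: mCPBA, CH2Cl2, 0 → 25 °C; aqueous NaHCO3 wash; then Et3N (cat.), MeOH, 25 °C
Reagents that add atoms: 3-chloroperbenzoic acid, OOC(=O)c1cccc(Cl)c1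
Why: Baeyer–Villiger (Dakin-type) oxidation: the aryl group, made electron-rich by the ortho alkoxy donor, migrates in preference to hydride. The formate is then methanolysed under mild base that leaves the acetal untouched.

Step 5
Reactants: 7 5-bromo-2-(methoxymethoxy)phenol; 8 prenyl bromide
Product: 9 4-bromo-1-(methoxymethoxy)-2-[(3-methylbut-2-en-1-yl)oxy]benzene
Conditions: K2CO3, DMF, 25 °C
Reagents that add atoms: none
Why: Williamson ether synthesis, SN2 at the unhindered primary allylic carbon. The only free oxygen is the future O3', so the prenyl group can go nowhere else.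

Step 6
Reactants: 9 4-bromo-1-(methoxymethoxy)-2-[(3-methylbut-2-en-1-yl)oxy]benzene
Product: 11 2-Ar-4,4,5,5-tetramethyl-1,3,2-dioxaborolane, via aryllithium 10 (not isolated)
Conditions: n-BuLi, THF, −78 °C; then iPrOBpin, −78 → 25 °C; H2O
Reagents that add atoms: n-butyllithium, CCCC[Li] (supplies the lithium of 10 only); 2-isopropoxy-4,4,5,5-tetramethyl-1,3,2-dioxaborolane, CC(C)OB1OC(C)(C)C(C)(C)O1
Why: Bromine–lithium exchange at −78 °C is much faster than ortho-lithiation or deprotonation at the allylic OCH2, and the aryllithium is trapped by the borate. Making the boronate without palladium keeps the prenyl ether away from zerovalent palladium at this stage.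

Step 7
Reactants: 3 2-(hydroxymethyl)-6-iodo-5-(methoxymethoxy)-4H-pyran-4-one; 11 2-Ar-4,4,5,5-tetramethyl-1,3,2-dioxaborolane
Product: 12 2-(hydroxymethyl)-5-(methoxymethoxy)-6-Ar-4H-pyran-4-one
Conditions: Pd(dppf)Cl2 (3 mol %), K3PO4, 1,4-dioxane/H2O (10:1), 60 °C
Reagents that add atoms: none
Why: Suzuki–Miyaura coupling. The C–I bond of the vinylogous acyl iodide adds to palladium fast at moderate temperature, and a chelating bisphosphine with a mild phosphate base limits both hydrolysis of the iodide and π-allyl ionisation of the prenyl ether. The free alcohol is tolerated.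

Step 8
Reactants: 12 2-(hydroxymethyl)-5-(methoxymethoxy)-6-Ar-4H-pyran-4-one
Product: 13 5-(methoxymethoxy)-6-Ar-4-oxo-4H-pyran-2-carbaldehyde
Conditions: Dess–Martin periodinane, CH2Cl2, 0 → 25 °C
Reagents that add atoms: none
Why: Dess–Martin oxidation of a primary alcohol to the aldehyde without over-oxidation. The reagent is neutral enough for the acetals and does not touch the trisubstituted alkene.

Step 9
Reactants: 14 diethyl (hydroxymethyl)phosphonate
Product: 15 diethyl [(methoxymethoxy)methyl]phosphonate
Conditions: MOMCl, iPr2NEt, CH2Cl2, 0 → 25 °C
Reagents that add atoms: chloromethyl methyl ether, COCCl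
Why: Standard acetal protection of a primary alcohol; this oxygen becomes O7.

Step 10
Reactants: 15 diethyl [(methoxymethoxy)methyl]phosphonate
Product: 17 racemic diethyl [1-(methoxymethoxy)-2-oxopropyl]phosphonate, via lithiated phosphonate 16 (not isolated)
Conditions: LDA (1.05 equiv), THF, −78 °C; then N-methoxy-N-methylacetamide, −78 → 0 °C; AcOH
Reagents that add atoms: lithium diisopropylamide, CC(C)N([Li])C(C)C (supplies the lithium of 16 only); N-methoxy-N-methylacetamide, CC(=O)N(C)OC
Why: Acylation of a phosphoryl-stabilised α-alkoxy carbanion. The Weinreb amide holds the adduct as a chelated tetrahedral intermediate until the quench, so the acidic β-ketophosphonate never consumes the carbanion and one equivalent of base suffices. The stereocentre at the phosphonate carbon is irrelevant because it becomes sp2 in step 11.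

Step 11
Reactants: 13 5-(methoxymethoxy)-6-Ar-4-oxo-4H-pyran-2-carbaldehyde; 17 racemic diethyl [1-(methoxymethoxy)-2-oxopropyl]phosphonate
Product: 18 (3Z)-3-(methoxymethoxy)-4-[5-(methoxymethoxy)-6-Ar-4-oxo-4H-pyran-2-yl]but-3-en-2-one
Conditions: LiCl, DBU, MeCN, 0 → 25 °C
Reagents that add atoms: none
Why: Horner–Wadsworth–Emmons olefination under Masamune–Roush conditions, which are mild enough for the electrophilic pyranone aldehyde. The 3Z isomer (pyranone trans to the acetyl group) should predominate, and any 3E isomer is carried on unseparated because both converge in step 13.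

Step 12
Reactants: 18 (3Z)-3-(methoxymethoxy)-4-[5-(methoxymethoxy)-6-Ar-4-oxo-4H-pyran-2-yl]but-3-en-2-one
Product: 19 6-[(1Z)-3-(tert-butyldimethylsilyloxy)-2-(methoxymethoxy)buta-1,3-dien-1-yl]-3-(methoxymethoxy)-2-Ar-4H-pyran-4-one
Conditions: TBSOTf, Et3N, CH2Cl2, −78 → 0 °C; filtration through Et3N-deactivated silica
Reagents that add atoms: tert-butyldimethylsilyl trifluoromethanesulfonate, CC(C)(C)[Si](C)(C)OS(=O)(=O)C(F)(F)F
Why: Soft enolisation and O-silylation of a methyl ketone. Only the methyl group has α-hydrogens, so the 2-silyloxydiene forms with unambiguous regiochemistry and unchanged C7=C8 geometry. Low temperature and excess amine keep the silyl triflate from opening the acetals.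

Step 13
Reactants: 19 6-[(1Z)-3-(tert-butyldimethylsilyloxy)-2-(methoxymethoxy)buta-1,3-dien-1-yl]-3-(methoxymethoxy)-2-Ar-4H-pyran-4-one
Product: 22 6-(tert-butyldimethylsilyloxy)-3,7-bis(methoxymethoxy)-2-Ar-4H-chromen-4-one, via 1E diene 20 (not isolated), via 4a,5-dihydrochromone 21 (not isolated)
Conditions: 390 nm LED, o-xylene (0.01 M), Ar, 140 °C; then activated MnO2, 25 °C
Reagents that add atoms: none
Why: Proposed new method: irradiation interconverts the geometric isomers about C7=C8, and only 20, with the pyranone and C6 cis, can fold into the s-cis,s-cis triene C4a=C8a–C8=C7–C6=C5 that undergoes thermal disrotatory 6π electrocyclisation, forming C4a–C5 and closing the six-membered carbocycle (ring A) in 21; since 20 is drained continuously, all of 19 should be funnelled through it. The closest known reaction type is the thermal 6π electrocyclisation and dehydrogenation of 2,3-divinylindoles and divinylbenzofurans to carbazoles and dibenzofurans, where a weakly aromatic heterocyclic C=C bond is one triene terminus just as the pyranone C4a=C8a bond is here. MnO2 (tetravalent manganese) then removes the hydrogens at C4a and C5, directly or after a hydrogen shift to the 5,8-dihydro isomer, which restores the pyranone and aromatises ring A. The only stereocentre formed, C4a of 21, is racemic and is erased by the oxidation, so no stereocontrol is needed. Regioselectivity is fixed by the substrate, because C8a has the ring oxygen on its other side and C4a is the only carbon that can close; the adjacent oxygen substituents at C6 and C7 favour the s-cis diene. Light feeds the reactive isomer in place of iodine, which would iodinate the silyl dienol ether, and in place of a higher temperature, because 140 °C stays below the usual onset of Claisen rearrangement of an aryl prenyl ether. MnO2 is preferred to DDQ, which cleaves prenyl ethers oxidatively, and it is added promptly so that no double-bond migration and β-elimination in 21 can expel the C6 or C7 oxygen.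

Step 14
Reactants: 22 6-(tert-butyldimethylsilyloxy)-3,7-bis(methoxymethoxy)-2-Ar-4H-chromen-4-one
Product: 23 3,6,7-trihydroxy-2-{4-hydroxy-3-[(3-methylbut-2-en-1-yl)oxy]phenyl}-4H-chromen-4-one
Conditions: HCl (1.25 M in MeOH), THF, 0 → 25 °C
Reagents that add atoms: none
Why: Acid-catalysed acetal solvolysis through the methoxymethyl oxocarbenium ion removes the three MOM groups, and the aryl silyl ether is cleaved in acidic methanol at a comparable rate, so one operation replaces a fluoride step and an acid step. The prenyl ether would have to ionise to the far less stabilised dimethylallyl cation and should survive, and an acidic finish keeps the catechol and the enol from air oxidation.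

## Compound list

1 | kojic acid (5-hydroxy-2-(hydroxymethyl)-4H-pyran-4-one) | OCc1cc(=O)c(O)co1 | starting material
2 | 5-hydroxy-2-(hydroxymethyl)-6-iodo-4H-pyran-4-one | OCc1cc(=O)c(O)c(I)o1 | intermediate
3 | 2-(hydroxymethyl)-6-iodo-5-(methoxymethoxy)-4H-pyran-4-one | OCc1cc(=O)c(OCOC)c(I)o1 | intermediate
4 | 5-bromosalicylaldehyde (5-bromo-2-hydroxybenzaldehyde) | O=Cc1cc(Br)ccc1O | starting material
5 | 5-bromo-2-(methoxymethoxy)benzaldehyde | O=Cc1cc(Br)ccc1OCOC | intermediate
6 | 5-bromo-2-(methoxymethoxy)phenyl formate | O=COc1cc(Br)ccc1OCOC | intermediate (not isolated)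
7 | 5-bromo-2-(methoxymethoxy)phenol | Oc1cc(Br)ccc1OCOC | intermediate
8 | prenyl bromide (1-bromo-3-methylbut-2-ene) | CC(C)=CCBr | starting material
9 | 4-bromo-1-(methoxymethoxy)-2-[(3-methylbut-2-en-1-yl)oxy]benzene | CC(C)=CCOc1cc(Br)ccc1OCOC | intermediate
10 | {4-(methoxymethoxy)-3-[(3-methylbut-2-en-1-yl)oxy]phenyl}lithium | [Li]c1ccc(OCOC)c(OCC=C(C)C)c1 | intermediate (not isolated)
11 | 2-{4-(methoxymethoxy)-3-[(3-methylbut-2-en-1-yl)oxy]phenyl}-4,4,5,5-tetramethyl-1,3,2-dioxaborolane | CC(C)=CCOc1cc(B2OC(C)(C)C(C)(C)O2)ccc1OCOC | intermediate
12 | 2-(hydroxymethyl)-5-(methoxymethoxy)-6-{4-(methoxymethoxy)-3-[(3-methylbut-2-en-1-yl)oxy]phenyl}-4H-pyran-4-one | OCc1cc(=O)c(OCOC)c(-c2ccc(OCOC)c(OCC=C(C)C)c2)o1 | intermediate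
13 | 5-(methoxymethoxy)-6-{4-(methoxymethoxy)-3-[(3-methylbut-2-en-1-yl)oxy]phenyl}-4-oxo-4H-pyran-2-carbaldehyde | O=Cc1cc(=O)c(OCOC)c(-c2ccc(OCOC)c(OCC=C(C)C)c2)o1 | intermediate
14 | diethyl (hydroxymethyl)phosphonate | CCOP(=O)(CO)OCC | starting material
15 | diethyl [(methoxymethoxy)methyl]phosphonate | CCOP(=O)(COCOC)OCC | intermediate
16 | diethyl [lithio(methoxymethoxy)methyl]phosphonate | [Li]C(OCOC)P(=O)(OCC)OCC | intermediate (not isolated)
17 | diethyl [1-(methoxymethoxy)-2-oxopropyl]phosphonate (racemic) | CCOP(=O)(OCC)C(OCOC)C(C)=O | intermediate
18 | (3Z)-3-(methoxymethoxy)-4-[5-(methoxymethoxy)-6-{4-(methoxymethoxy)-3-[(3-methylbut-2-en-1-yl)oxy]phenyl}-4-oxo-4H-pyran-2-yl]but-3-en-2-one | CC(=O)/C(OCOC)=C/c1cc(=O)c(OCOC)c(-c2ccc(OCOC)c(OCC=C(C)C)c2)o1 | intermediate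
19 | 6-[(1Z)-3-(tert-butyldimethylsilyloxy)-2-(methoxymethoxy)buta-1,3-dien-1-yl]-3-(methoxymethoxy)-2-{4-(methoxymethoxy)-3-[(3-methylbut-2-en-1-yl)oxy]phenyl}-4H-pyran-4-one | C=C(O[Si](C)(C)C(C)(C)C)/C(OCOC)=C/c1cc(=O)c(OCOC)c(-c2ccc(OCOC)c(OCC=C(C)C)c2)o1 | intermediate
20 | 6-[(1E)-3-(tert-butyldimethylsilyloxy)-2-(methoxymethoxy)buta-1,3-dien-1-yl]-3-(methoxymethoxy)-2-{4-(methoxymethoxy)-3-[(3-methylbut-2-en-1-yl)oxy]phenyl}-4H-pyran-4-one | C=C(O[Si](C)(C)C(C)(C)C)/C(OCOC)=C\c1cc(=O)c(OCOC)c(-c2ccc(OCOC)c(OCC=C(C)C)c2)o1 | intermediate (not isolated)
21 | 6-(tert-butyldimethylsilyloxy)-3,7-bis(methoxymethoxy)-2-{4-(methoxymethoxy)-3-[(3-methylbut-2-en-1-yl)oxy]phenyl}-4a,5-dihydro-4H-chromen-4-one (racemic at C4a) | O=C1C(OCOC)=C(c2ccc(OCOC)c(OCC=C(C)C)c2)OC2=CC(OCOC)=C(O[Si](C)(C)C(C)(C)C)CC12 | intermediate (not isolated)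
22 | 6-(tert-butyldimethylsilyloxy)-3,7-bis(methoxymethoxy)-2-{4-(methoxymethoxy)-3-[(3-methylbut-2-en-1-yl)oxy]phenyl}-4H-chromen-4-one | CC(C)=CCOc1cc(-c2oc3cc(OCOC)c(O[Si](C)(C)C(C)(C)C)cc3c(=O)c2OCOC)ccc1OCOC | intermediate
23 | 3,6,7-trihydroxy-2-{4-hydroxy-3-[(3-methylbut-2-en-1-yl)oxy]phenyl}-4H-chromen-4-one | CC(C)=CCOc1cc(-c2oc3cc(O)c(O)cc3c(=O)c2O)ccc1O | target

## Step count and least certain steps

Total step count: 14. Longest linear sequence: 10 steps (4 → 5 → 7 → 9 → 11 → 12 → 13 → 18 → 19 → 22 → 23, that is steps 3 to 8 and 11 to 14).

**Step 13 (key step, proposed new method).**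
- Ring closure at C4a costs the pyranone its cyclic conjugation. It may be too slow at a temperature that the silyl dienol ether and the prenyl ether tolerate.
- Irradiation may drive dimerisation or other photochemistry of the dienyl pyranone, not only geometric isomerisation.
- In the dihydro stage, double-bond migration followed by β-elimination could expel the C6 or C7 oxygen before the oxidant acts.
- Fallback, known chemistry only, from 9 back to the route at 23:
  - Bromine–lithium exchange on 9 (n-BuLi, THF, −78 °C) and quenching with DMF would give 4-(methoxymethoxy)-3-[(3-methylbut-2-en-1-yl)oxy]benzaldehyde F1.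
  - Commercial 1-(2,4,5-trihydroxyphenyl)ethan-1-one would be alkylated twice with MOMCl and K2CO3 to 1-[2-hydroxy-4,5-bis(methoxymethoxy)phenyl]ethan-1-one F2, the hydrogen-bonded ortho hydroxyl staying free.
  - Claisen–Schmidt condensation of F1 with F2 (KOH, EtOH) would give the chalcone (2E)-1-[2-hydroxy-4,5-bis(methoxymethoxy)phenyl]-3-{4-(methoxymethoxy)-3-[(3-methylbut-2-en-1-yl)oxy]phenyl}prop-2-en-1-one F3.
  - Algar–Flynn–Oyamada oxidation (H2O2, NaOH, MeOH) would close ring C to 3-hydroxy-6,7-bis(methoxymethoxy)-2-{4-(methoxymethoxy)-3-[(3-methylbut-2-en-1-yl)oxy]phenyl}-4H-chromen-4-one F4.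
  - The conditions of step 14 would then take F4 to 23.

**Step 11.**
- Addition of the hindered, alkoxy-substituted phosphonate anion may be sluggish.
- Base-induced degradation of the very electrophilic aldehyde (hydration, conjugate attack on the pyranone) can then compete.
- Fallback, from 13 back to the route at 18:
  - Commercial hydroxyacetone would be protected with MOMCl and iPr2NEt as 1-(methoxymethoxy)propan-2-one F5.
  - An amine-catalysed aldol addition (pyrrolidine, AcOH, DMSO) of F5 to 13 should occur at the oxygen-bearing carbon, as is usual for protected hydroxyacetones. It would give 4-hydroxy-3-(methoxymethoxy)-4-[5-(methoxymethoxy)-6-{4-(methoxymethoxy)-3-[(3-methylbut-2-en-1-yl)oxy]phenyl}-4-oxo-4H-pyran-2-yl]butan-2-one F6 as a mixture of racemic diastereomers.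
  - Mesylation and elimination (MsCl, Et3N, CH2Cl2, 0 °C) would deliver 18.

**Step 7.**
- Hydroxide or water may displace iodide from the vinylogous acyl iodide, or protodeiodination may occur, faster than transmetalation.
- The prenyl ether may ionise on zerovalent palladium.
- Fallback, from 9 back to the route at 12:
  - The aryllithium from 9 (n-BuLi, THF, −78 °C) would be quenched with Bu3SnCl to give tributyl{4-(methoxymethoxy)-3-[(3-methylbut-2-en-1-yl)oxy]phenyl}stannane F7.
  - F7 would be coupled with 3 under base-free Stille conditions (Pd2(dba)3 as zerovalent palladium source, AsPh3, CuI, DMF, 50 °C) to give 12.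
  - This removes the aqueous base that causes the hydrolytic loss.

**Step 14.**
- Ionisation of the allylic C–O bond of the prenyl ether, or transfer of the freed prenyl cation to the electron-rich rings, may compete with slow removal of the last acetal or of the silyl group.
- Fallback, from 22 back to the route at 23:
  - Buffered fluoride (TBAF, AcOH, THF, 0 °C) would give 6-hydroxy-3,7-bis(methoxymethoxy)-2-{4-(methoxymethoxy)-3-[(3-methylbut-2-en-1-yl)oxy]phenyl}-4H-chromen-4-one F8.
  - The three acetals would then be removed without protic acid by silyl triflate-mediated cleavage buffered with a pyridine base (TMSOTf, 2,2'-bipyridyl, CH2Cl2, 0 °C; then H2O) to give 23.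

## Further compounds

F1 | step 13 | 4-(methoxymethoxy)-3-[(3-methylbut-2-en-1-yl)oxy]benzaldehyde | O=Cc1ccc(OCOC)c(OCC=C(C)C)c1
F2 | step 13 | 1-[2-hydroxy-4,5-bis(methoxymethoxy)phenyl]ethan-1-one | CC(=O)c1cc(OCOC)c(OCOC)cc1O
F3 | step 13 | (2E)-1-[2-hydroxy-4,5-bis(methoxymethoxy)phenyl]-3-{4-(methoxymethoxy)-3-[(3-methylbut-2-en-1-yl)oxy]phenyl}prop-2-en-1-one | O=C(/C=C/c1ccc(OCOC)c(OCC=C(C)C)c1)c1cc(OCOC)c(OCOC)cc1O
F4 | step 13 | 3-hydroxy-6,7-bis(methoxymethoxy)-2-{4-(methoxymethoxy)-3-[(3-methylbut-2-en-1-yl)oxy]phenyl}-4H-chromen-4-one | CC(C)=CCOc1cc(-c2oc3cc(OCOC)c(OCOC)cc3c(=O)c2O)ccc1OCOC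
F5 | step 11 | 1-(methoxymethoxy)propan-2-one | COCOCC(C)=O
F6 | step 11 | 4-hydroxy-3-(methoxymethoxy)-4-[5-(methoxymethoxy)-6-{4-(methoxymethoxy)-3-[(3-methylbut-2-en-1-yl)oxy]phenyl}-4-oxo-4H-pyran-2-yl]butan-2-one (mixture of racemic diastereomers) | CC(=O)C(OCOC)C(O)c1cc(=O)c(OCOC)c(-c2ccc(OCOC)c(OCC=C(C)C)c2)o1
F7 | step 7 | tributyl{4-(methoxymethoxy)-3-[(3-methylbut-2-en-1-yl)oxy]phenyl}stannane | CCCC[Sn](CCCC)(CCCC)c1ccc(OCOC)c(OCC=C(C)C)c1
F8 | step 14 | 6-hydroxy-3,7-bis(methoxymethoxy)-2-{4-(methoxymethoxy)-3-[(3-methylbut-2-en-1-yl)oxy]phenyl}-4H-chromen-4-one | CC(C)=CCOc1cc(-c2oc3cc(OCOC)c(O)cc3c(=O)c2OCOC)ccc1OCOC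
A1 | alternative 1 | methyl coumalate (methyl 2-oxo-2H-pyran-5-carboxylate) | COC(=O)C1=COC(=O)C=C1
A2 | alternative 1 | 1,1-bis(trimethylsilyloxy)-2-[(3-methylbut-2-en-1-yl)oxy]ethene | CC(C)=CCOC=C(O[Si](C)(C)C)O[Si](C)(C)C
A3 | alternative 1 | methyl 4-hydroxy-3-[(3-methylbut-2-en-1-yl)oxy]benzoate | COC(=O)c1ccc(O)c(OCC=C(C)C)c1
A4 | alternative 2 | 1-iodo-2,4,5-tris(methoxymethoxy)benzene | COCOc1cc(OCOC)c(OCOC)cc1I
A5 | alternative 2 | 2-(methoxymethoxy)-1-{4-(methoxymethoxy)-3-[(3-methylbut-2-en-1-yl)oxy]phenyl}ethan-1-one | COCOCC(=O)c1ccc(OCOC)c(OCC=C(C)C)c1
A6 | alternative 2 | carbon monoxide | [C-]#[O+]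
A7 | alternative 2 | 2-(methoxymethoxy)-1-{4-(methoxymethoxy)-3-[(3-methylbut-2-en-1-yl)oxy]phenyl}-3-[2,4,5-tris(methoxymethoxy)phenyl]propane-1,3-dione (racemic, enolisable) | COCOC(C(=O)c1ccc(OCOC)c(OCC=C(C)C)c1)C(=O)c1cc(OCOC)c(OCOC)cc1OCOC
A8 | alternative 3 | 2-[2-formyl-4,5-bis(methoxymethoxy)phenoxy]-2-{4-(methoxymethoxy)-3-[(3-methylbut-2-en-1-yl)oxy]phenyl}acetaldehyde (racemic) | O=CC(Oc1cc(OCOC)c(OCOC)cc1C=O)c1ccc(OCOC)c(OCC=C(C)C)c1
A9 | alternative 3 | trans-3-hydroxy-6,7-bis(methoxymethoxy)-2-{4-(methoxymethoxy)-3-[(3-methylbut-2-en-1-yl)oxy]phenyl}chroman-4-one (racemic, 2R,3R enantiomer drawn) | O=C1c2cc(OCOC)c(OCOC)cc2O[C@H](c2ccc(OCOC)c(OCC=C(C)C)c2)[C@H]1O
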